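**Retrosynthetic overview**

- The target is traced back to the bis-silylated 2,4-cis-4-methoxyflavan 17: the two phenols are unmasked last, and the C4 ketone comes from a C4 methyl ether by hydrolysis and oxidation.
- The strategy rests on ring C (O1–C2–C3–C4–C4a–C8a), the only ring that has to be built. Its O1–C2 and C3–C4 bonds are cut together as a hetero-[4+2] between an ortho-quinone methide spanning O1, C8a, C4a and C4 (from salicylaldehyde 10 and trimethyl orthoformate 14) and the vinyl group of styrene 13 (C2, C3). A chiral phosphoric acid is to set C2 as S.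
- Aldehyde 10: ring A is resorcinol; the C8–geranyl bond and the C4a–CHO bond come from two successive directed ortho-lithiations of its bis(methoxymethyl) ether, then a protecting-group exchange.
- Styrene 13 comes from 4-acetoxystyrene. Rings A and B are bought; ring C is formed in step 8.

Key step: step 8

Abbreviations: geranyl = (2E)-3,7-dimethylocta-2,6-dien-1-yl; MOM = methoxymethyl; TBS = tert-butyldimethylsilyl; TRIP = 3,3'-bis(2,4,6-triisopropylphenyl)-1,1'-binaphthyl-2,2'-diyl hydrogen phosphate.

No direct precedent fixes the sense of induction of the phosphoric acid with this substrate pair; the acid is defined as the enantiomer that gives the (2S) series.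

**Route**

Step 1
Reactants: 1 resorcinol
Product: 2 1,3-bis(methoxymethoxy)benzene
Conditions: MOMCl (2.5 equiv), i-Pr2NEt, CH2Cl2, 0 °C to rt
Reagents that add atoms: chloromethyl methyl ether (MOMCl), COCCl
Why: Double O-alkylation of the phenol with an α-chloro ether under amine base (Williamson-type acetal formation) installs the two MOM ethers that later direct both lithiations.

Step 2
Reactants: 2 1,3-bis(methoxymethoxy)benzene; 3 geranyl bromide
Product: 5 2-geranyl-1,3-bis(methoxymethoxy)benzene, via aryllithium 4 (not isolated)
Conditions: n-BuLi (1.1 equiv), THF, 0 °C to rt; CuI (10 mol %), 3, −78 °C to rt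
Reagents that add atoms: none
Why: Directed ortho-metalation removes the C2 proton flanked by both MOM ethers, and the aryllithium is allylated at the primary carbon of the bromide (copper-assisted SN2), which leaves the (E)-alkene intact.

Step 3
Reactants: 5 2-geranyl-1,3-bis(methoxymethoxy)benzene
Product: 8 3-geranyl-2,4-bis(methoxymethoxy)benzaldehyde, via aryllithium 6 (not isolated), via lithium hemiaminal alkoxide 7 (not isolated)
Conditions: n-BuLi (1.3 equiv), TMEDA, THF, −10 to 0 °C; DMF, 0 °C to rt; H2O
Reagents that add atoms: N,N-dimethylformamide (DMF), CN(C)C=O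
Why: A second directed ortho-metalation at the position next to a MOM ether, followed by formylation with DMF (Bouveault-type), should outrun deprotonation of the benzylic-allylic CH2 because the base is pre-coordinated to the acetal oxygens.

Step 4
Reactants: 8 3-geranyl-2,4-bis(methoxymethoxy)benzaldehyde
Product: 9 3-geranyl-2,4-dihydroxybenzaldehyde
Conditions: HCl (3 M aq), MeOH, 45 °C
Reagents that add atoms: none
Why: Acid-catalysed transacetalisation of both MOM ethers to methanol (acetal cleavage) frees the two phenols, and the moderate temperature is chosen so that the geranyl alkenes are not protonated and cyclised.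

Step 5
Reactants: 9 3-geranyl-2,4-dihydroxybenzaldehyde
Product: 10 3-geranyl-2-hydroxy-4-(tert-butyldimethylsilyloxy)benzaldehyde
Conditions: TBSCl (1.05 equiv), imidazole, CH2Cl2, 0 °C
Reagents that add atoms: tert-butyldimethylsilyl chloride (TBSCl), CC(C)(C)[Si](C)(C)Cl
Why: Regioselective O-silylation: the 2-hydroxyl is hydrogen-bonded to the aldehyde and flanked on both sides, so the free, more acidic 4-hydroxyl para to the formyl group reacts first with one equivalent of silyl chloride.

Step 6
Reactants: 11 4-acetoxystyrene
Product: 12 4-vinylphenol
Conditions: K2CO3 (cat.), MeOH, 0 °C to rt; used crude at once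
Reagents that add atoms: none
Why: Base-catalysed transesterification (methanolysis) of the aryl acetate releases the phenol under conditions cold and brief enough to avoid polymerisation of the vinylphenol.

Step 7
Reactants: 12 4-vinylphenol
Product: 13 4-(tert-butyldimethylsilyloxy)styrene
Conditions: TBSCl, imidazole, CH2Cl2, 0 °C to rt
Reagents that add atoms: tert-butyldimethylsilyl chloride (TBSCl), CC(C)(C)[Si](C)(C)Cl
Why: Imidazole-promoted O-silylation of the phenol gives a non-acidic, electron-rich styrene suited to act as the two-carbon partner.

Step 8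
Reactants: 10 3-geranyl-2-hydroxy-4-(tert-butyldimethylsilyloxy)benzaldehyde; 13 4-(tert-butyldimethylsilyloxy)styrene; 14 trimethyl orthoformate
Product: 17 (2S,4S)-8-geranyl-4-methoxy-7-(tert-butyldimethylsilyloxy)-2-[4-(tert-butyldimethylsilyloxy)phenyl]chromane (2,4-cis), via dimethyl acetal 15 (not isolated), via methoxy ortho-quinone methide 16 (not isolated)
Conditions: TRIP (10 mol %, as the single enantiomer giving (2S,4S)-17), 14 (1.5 equiv), 5 Å MS, PhMe, rt; then 13 (2.5 equiv, slow addition), −20 °C
Reagents that add atoms: none
Why: Proposed new method: the phosphoric acid, a stronger acid than the pyridinium salts that already promote orthoformate acetalisation, should convert 10 and 14 into acetal 15 and then expel methanol from it to give the methoxy-bearing ortho-quinone methide 16, which stays bound to the chiral phosphate as a hydrogen-bonded ion pair (its protonated form is the O-methyl oxocarbenium ion of the phenol) inside the pocket of the two triisopropylphenyl groups. Ring C then closes in one inverse-demand hetero-Diels–Alder [4+2] event in which C–C bonding between the CH2 terminus of 13 (future C3) and C4 runs ahead of C–O bonding, the positive charge building at the future C2 being delocalised into the 4-silyloxyphenyl ring until the ring A oxygen (O1) closes onto it. The closest known reactions are the achiral-acid three-component condensation of salicylaldehydes, orthoformates and styrenes to 2,4-cis-4-alkoxy-2-arylchromans and the chiral Brønsted acid catalysed [4+2] cycloaddition of ortho-quinone methides generated in situ with styrenes; joining the two under one chiral acid is the untested element. C4 is fixed by the face of 16 that the phosphate leaves open, and C2 is fixed relative to C4 by an endo approach that places the aryl group and the methoxy group cis, so that (4S) face selection is relayed into (2S). The step needs enantio-, diastereo-, regio- and chemoselectivity: the sense of addition is dictated by pairing the nucleophilic CH2 terminus with the electrophilic C4, the silyloxystyrene is far more nucleophilic than the trialkyl alkenes of the geranyl chain, and the 7-silyloxy group para to C4 lets a weak acid ionise 15 at low temperature, which spares the geranyl chain and both silyl ethers; C4 is sacrificial (it becomes the carbonyl carbon), so only the C2 configuration has to be carried on.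

Step 9
Reactants: 17 (2S,4S)-8-geranyl-4-methoxy-7-(tert-butyldimethylsilyloxy)-2-[4-(tert-butyldimethylsilyloxy)phenyl]chromane
Product: 18 (2S)-8-geranyl-7-(tert-butyldimethylsilyloxy)-2-[4-(tert-butyldimethylsilyloxy)phenyl]chroman-4-ol (C4 epimer mixture)
Conditions: p-TsOH·H2O (10 mol %), THF/H2O (5:1), 0 °C to rt
Reagents that add atoms: water, O
Why: SN1 solvolysis (acetal-type hydrolysis) of the C4 methyl ether should proceed under acid too weak to cleave aryl silyl ethers or open the O1–C2 bond, because the C4 cation is stabilised by O1 ortho and the 7-silyloxy group para; the C4 configuration is irrelevant and C2 is not touched.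

Step 10
Reactants: 18 (2S)-8-geranyl-7-(tert-butyldimethylsilyloxy)-2-[4-(tert-butyldimethylsilyloxy)phenyl]chroman-4-ol
Product: 19 (2S)-8-geranyl-7-(tert-butyldimethylsilyloxy)-2-[4-(tert-butyldimethylsilyloxy)phenyl]chroman-4-one
Conditions: activated MnO2 (excess), CH2Cl2, rt
Reagents that add atoms: none
Why: Benzylic alcohol oxidation with activated MnO2 is selective for the electron-rich benzylic carbinol over the allylic C–H bonds of the geranyl chain and runs under neutral conditions, so both C4 epimers converge on one ketone without epimerising C2.

Step 11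
Reactants: 19 (2S)-8-geranyl-7-(tert-butyldimethylsilyloxy)-2-[4-(tert-butyldimethylsilyloxy)phenyl]chroman-4-one
Product: 20 (2S)-7,4'-dihydroxy-8-geranylflavanone
Conditions: TBAF (2.4 equiv), AcOH (2.6 equiv), THF, 0 °C
Reagents that add atoms: none
Why: Fluoride-induced cleavage of both aryl silyl ethers (driven by Si–F bond formation) is buffered with acetic acid so that each phenoxide is protonated as it forms, which should suppress the base-induced retro-oxa-Michael ring opening that would racemise C2.

**Compound list**

1 | resorcinol | Oc1cccc(O)c1 | starting material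
2 | 1,3-bis(methoxymethoxy)benzene | COCOc1cccc(OCOC)c1 | intermediate
3 | geranyl bromide | CC(C)=CCC/C(C)=C/CBr | starting material
4 | [2,6-bis(methoxymethoxy)phenyl]lithium (not isolated) | [Li]c1c(OCOC)cccc1OCOC | intermediate
5 | 2-geranyl-1,3-bis(methoxymethoxy)benzene | CC(C)=CCC/C(C)=C/Cc1c(OCOC)cccc1OCOC | intermediate
6 | [3-geranyl-2,4-bis(methoxymethoxy)phenyl]lithium (not isolated) | CC(C)=CCC/C(C)=C/Cc1c(OCOC)ccc([Li])c1OCOC | intermediate
7 | lithium (dimethylamino)[3-geranyl-2,4-bis(methoxymethoxy)phenyl]methoxide (not isolated; carbinol carbon racemic) | CC(C)=CCC/C(C)=C/Cc1c(OCOC)ccc(C(O[Li])N(C)C)c1OCOC | intermediate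
8 | 3-geranyl-2,4-bis(methoxymethoxy)benzaldehyde | CC(C)=CCC/C(C)=C/Cc1c(OCOC)ccc(C=O)c1OCOC | intermediate
9 | 3-geranyl-2,4-dihydroxybenzaldehyde | CC(C)=CCC/C(C)=C/Cc1c(O)ccc(C=O)c1O | intermediate
10 | 3-geranyl-2-hydroxy-4-(tert-butyldimethylsilyloxy)benzaldehyde | CC(C)=CCC/C(C)=C/Cc1c(O[Si](C)(C)C(C)(C)C)ccc(C=O)c1O | intermediate
11 | 4-acetoxystyrene | C=Cc1ccc(OC(C)=O)cc1 | starting material
12 | 4-vinylphenol | C=Cc1ccc(O)cc1 | intermediate
13 | 4-(tert-butyldimethylsilyloxy)styrene | C=Cc1ccc(O[Si](C)(C)C(C)(C)C)cc1 | intermediate
14 | trimethyl orthoformate | COC(OC)OC | starting material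
15 | 3-geranyl-2-hydroxy-4-(tert-butyldimethylsilyloxy)benzaldehyde dimethyl acetal (not isolated) | CC(C)=CCC/C(C)=C/Cc1c(O[Si](C)(C)C(C)(C)C)ccc(C(OC)OC)c1O | intermediate
16 | 2-geranyl-6-(methoxymethylidene)-3-(tert-butyldimethylsilyloxy)cyclohexa-2,4-dien-1-one (not isolated; exocyclic alkene geometry not defined) | CC(C)=CCC/C(C)=C/CC1=C(O[Si](C)(C)C(C)(C)C)C=CC(=COC)C1=O | intermediate
17 | (2S,4S)-8-geranyl-4-methoxy-7-(tert-butyldimethylsilyloxy)-2-[4-(tert-butyldimethylsilyloxy)phenyl]chromane (2,4-cis) | CC(C)=CCC/C(C)=C/Cc1c(O[Si](C)(C)C(C)(C)C)ccc2c1O[C@H](c1ccc(O[Si](C)(C)C(C)(C)C)cc1)C[C@@H]2OC | intermediate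
18 | (2S)-8-geranyl-7-(tert-butyldimethylsilyloxy)-2-[4-(tert-butyldimethylsilyloxy)phenyl]chroman-4-ol (C4 epimer mixture) | CC(C)=CCC/C(C)=C/Cc1c(O[Si](C)(C)C(C)(C)C)ccc2c1O[C@H](c1ccc(O[Si](C)(C)C(C)(C)C)cc1)CC2O | intermediate
19 | (2S)-8-geranyl-7-(tert-butyldimethylsilyloxy)-2-[4-(tert-butyldimethylsilyloxy)phenyl]chroman-4-one | CC(C)=CCC/C(C)=C/Cc1c(O[Si](C)(C)C(C)(C)C)ccc2c1O[C@H](c1ccc(O[Si](C)(C)C(C)(C)C)cc1)CC2=O | intermediate
20 | (2S)-7,4'-dihydroxy-8-geranylflavanone | CC(C)=CCC/C(C)=C/Cc1c(O)ccc2c1O[C@H](c1ccc(O)cc1)CC2=O | target

**Step count**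

Total: 11 steps. Longest linear sequence: 9 steps (steps 1–5 and 8–11, from resorcinol).

**Steps most likely to fail**

1. Step 8 (proposed new method). The weak chiral acid may ionise acetal 15 too slowly. Face discrimination at the quinone methide may be poor because the silylated styrene offers no hydrogen-bond contact to the catalyst. The styrene may also be consumed by cationic oligomerisation, and an unselective ring closure would lower the enantiomeric purity at C2. Fallback: the assembly is run in its known racemic form and C2 is sorted afterwards. Setting out from 10, 13 and 14, p-TsOH·H2O (5 mol %) in CH2Cl2 at 0 °C should give racemic 2,4-cis-8-geranyl-4-methoxy-7-(tert-butyldimethylsilyloxy)-2-[4-(tert-butyldimethylsilyloxy)phenyl]chromane F1. Hydrolysis as in step 9 should give racemic 8-geranyl-7-(tert-butyldimethylsilyloxy)-2-[4-(tert-butyldimethylsilyloxy)phenyl]chroman-4-ol F2, and MnO2 oxidation as in step 10 the racemic bis-silyl flavanone F3. Kinetic resolution of F3 by asymmetric transfer hydrogenation follows, a known resolution of racemic flavanones (RuCl(p-cymene)[(R,R)-TsDPEN] or its enantiomer, HCO2H/Et3N, rt, stopped near half conversion, the catalyst enantiomer chosen so that the (2R)-ketone is reduced faster). It should turn the unwanted enantiomer into the (2R,4R)-cis-flavan-4-ol F4, which is removed by chromatography, and leave the (2S)-ketone, which rejoins the route at 19.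

2. Step 9. Once formed, the C4 cation may lose a C3 proton (dehydration to the 2H-chromene) or be trapped by an electron-rich arene of a second molecule faster than by water, and prolonged acid contact may begin to open the O1–C2 bond. Fallback: from 17 the C4–H bond is oxidised directly, without solvolysis and without the alcohol. DDQ (1.2 equiv) in CH2Cl2/pH 7 buffer at 0 °C should abstract hydride from the doubly activated benzylic ether position (the known DDQ oxidation of electron-rich benzylic ethers to carbonyl compounds). Water then converts the resulting O-methyl oxocarbenium ion, or the enol ether derived from it, through the hemiketal into the ketone with loss of methanol, and the route is rejoined at 19; no new isolated compound is made.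

3. Step 4. Under the protic acid needed to cleave both acetals, the freed phenols that flank the geranyl chain may add to its protonated proximal alkene (chroman formation), or the chain may cyclise on itself. Fallback: the protecting groups and the lithiation sequence are bypassed. Setting out from geranyl bromide 3 and commercial 2,4-dihydroxybenzaldehyde F5, direct C-alkylation of the phenoxide (KOH, H2O, rt) is a known, modest-yielding reaction of 2,4-dihydroxyaryl carbonyl compounds that needs chromatographic removal of the 5-geranyl and O-geranyl isomers. It should deliver the 3-geranyl product without any acid exposure and rejoin the route at 9.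

**Further compounds**

F1 | step 8 | racemic 2,4-cis-8-geranyl-4-methoxy-7-(tert-butyldimethylsilyloxy)-2-[4-(tert-butyldimethylsilyloxy)phenyl]chromane | CC(C)=CCC/C(C)=C/Cc1c(O[Si](C)(C)C(C)(C)C)ccc2c1OC(c1ccc(O[Si](C)(C)C(C)(C)C)cc1)CC2OC
F2 | step 8 | racemic 8-geranyl-7-(tert-butyldimethylsilyloxy)-2-[4-(tert-butyldimethylsilyloxy)phenyl]chroman-4-ol (C4 epimer mixture) | CC(C)=CCC/C(C)=C/Cc1c(O[Si](C)(C)C(C)(C)C)ccc2c1OC(c1ccc(O[Si](C)(C)C(C)(C)C)cc1)CC2O
F3 | step 8 | racemic 8-geranyl-7-(tert-butyldimethylsilyloxy)-2-[4-(tert-butyldimethylsilyloxy)phenyl]chroman-4-one | CC(C)=CCC/C(C)=C/Cc1c(O[Si](C)(C)C(C)(C)C)ccc2c1OC(c1ccc(O[Si](C)(C)C(C)(C)C)cc1)CC2=O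
F4 | step 8 | (2R,4R)-8-geranyl-7-(tert-butyldimethylsilyloxy)-2-[4-(tert-butyldimethylsilyloxy)phenyl]chroman-4-ol (2,4-cis) | CC(C)=CCC/C(C)=C/Cc1c(O[Si](C)(C)C(C)(C)C)ccc2c1O[C@@H](c1ccc(O[Si](C)(C)C(C)(C)C)cc1)C[C@H]2O
F0 | step 9 | none | none
F5 | step 4 | 2,4-dihydroxybenzaldehyde (purchased) | O=Cc1ccc(O)cc1O
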